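**Retrosynthetic overview**

1. Both flavone halves come from the same two pieces, acetophenone 1 (twice) and aldehyde 3 (twice). The only skeletal C–C coupling is done first, on the monomer, and gives the C2-symmetric biaryl diketone 2.
2. Double aldol condensation of 2 with 3 gives bichalcone 4. It has no heterocycle yet and carries no 6,8'' information: each ring has an "inner" OH (2/2', ortho to the axis) and an "outer" OH (4/4', para to the axis).
3. Key disconnection: the two pyranone O1–C2 bonds. Closing one arm through its inner oxygen (8-linked unit) and the other through its outer oxygen (6-linked unit) is what defines the target. One boron template in the inner-diol pocket is proposed to enforce this (5 → 6 → 7 → 8).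
4. Ring order: ring C of the 8-linked unit, then ring C of the 6-linked unit, then both dehydrogenated in the same flask to target 9.

Assumption: the SMILES has no stereodescriptor and no stereocentre; its only stereo-element, the hindered 6,8''-biaryl axis, is unspecified, so the compound is made as drawn with the axis unassigned (racemic).

**Route**

Step 1
Reactants: 1 2',6'-dihydroxy-4'-methoxyacetophenone (two molecules)
Product: 2 3,3'-diacetyl-2,2',4,4'-tetrahydroxy-6,6'-dimethoxybiphenyl (racemic axis)
Conditions: FeCl3 on SiO2 (1.1 equiv per 1), CH2Cl2, rt, stopped at ca. 60% conversion; 1 M HCl work-up, unreacted 1 recycled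
Reagents that add atoms: none
Why: Oxidative phenol homocoupling (trivalent iron is reduced to divalent iron); the two free ring positions of 1 are equivalent, each ortho to one OH and para to the other, so the only C–C dimer possible is the 3,3'-linked biaryl 2.

Step 2
Reactants: 2 3,3'-diacetyl-2,2',4,4'-tetrahydroxy-6,6'-dimethoxybiphenyl; 3 4-hydroxybenzaldehyde (3 equiv)
Product: 4 (2E,2'E)-1,1'-(2,2',4,4'-tetrahydroxy-6,6'-dimethoxybiphenyl-3,3'-diyl)bis[3-(4-hydroxyphenyl)prop-2-en-1-one] (bichalcone, racemic axis)
Conditions: KOH (60% aq, 20 equiv), EtOH, 50 °C, argon, 48 h; then poured into ice-cold 2 M HCl (pH 2–3), filtered cold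
Reagents that add atoms: none
Why: Double Claisen–Schmidt aldol condensation with E1cB dehydration gives the E,E-dienone; in strong alkali the product stays as the open-chain chalcone polyphenoxide (flavanones ring-open under these conditions) and cold acidification isolates it before either arm can cyclise.

Step 3
Reactants: 4 bichalcone
Product: 9 DMGF (7,7''-di-O-methylagathisflavone; 5,5''-dihydroxy-2,2''-bis(4-hydroxyphenyl)-7,7''-dimethoxy-6,8''-bi-4H-chromene-4,4''-dione), via hydroxyboronate ate complex 5 (not isolated), via mono-cyclised hemiboronate 6 (not isolated), via biflavanone boron chelate 7 (not isolated), via 6,8''-biflavanone 8 (not isolated)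
Conditions: 4, 3,5-(CF3)2C6H3B(OH)2 (1.05 equiv), THF, rt, 1 h; N-methylmorpholine (1.0 equiv), 0 °C → rt, 12 h; then AcOH (3 equiv), H2O (5 equiv); then DMSO, I2 (20 mol %), 120 °C, 3 h (THF distilled off); aq. Na2S2O3 work-up
Reagents that add atoms: none
Why: Proposed new method: a boron-templated, desymmetrising double oxa-Michael cyclisation that forms both pyranone C–O bonds and fixes the 6,8'' connectivity. One monoarylboron unit is bound by the two inner (2,2') phenols as a tetracoordinate hydroxyboronate (5; the weak base ionises only the Lewis-acidic boronate, not the phenols), and because boron has only four valences it treats the two arms differently: (a) a boron-bound inner oxygen is the only ate-activated oxygen nucleophile and lies syn to Cα, since that arm's carbonyl is hydrogen-bonded to its outer OH, so it adds 6-endo to its own enone and leaves boron (first C–O bond, 8-linked ring, 6); (b) the boron, now neutral and Lewis acidic and still esterified to the inner oxygen of the second arm, chelates that arm's carbonyl, which masks the inner oxygen, activates the enone and turns Cα toward the outer OH, which closes the second C–O bond (6-linked ring, 7). The reverse order of these two events gives the same pattern, and the 6,6'' and 8,8'' closures are disfavoured while exactly one boron stays in the pocket. Closest known reaction types: borinic- and boronic-acid activation of diols as tetracoordinate boron alkoxides for self-limiting mono-functionalisation, boronic-acid-mediated oxa-Michael addition, and the rule that in 2',6'-dihydroxychalcones the carbonyl-chelated hydroxyl becomes 5-OH. The last stage is known chemistry: iodine-catalysed DMSO dehydrogenation of flavanones to flavones, which removes both C2 stereocentres so that no new stereocentre needs control.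

**Compound list**

1 | 2',6'-dihydroxy-4'-methoxyacetophenone | CC(=O)c1c(O)cc(OC)cc1O | starting material
2 | 3,3'-diacetyl-2,2',4,4'-tetrahydroxy-6,6'-dimethoxybiphenyl (racemic axis) | CC(=O)c1c(O)cc(OC)c(-c2c(O)c(C(C)=O)c(O)cc2OC)c1O | intermediate
3 | 4-hydroxybenzaldehyde | O=Cc1ccc(O)cc1 | starting material
4 | E,E-bichalcone of 2 with two 4-hydroxycinnamoyl arms | O=C(/C=C/c1ccc(O)cc1)c1c(O)cc(OC)c(-c2c(O)c(C(=O)/C=C/c3ccc(O)cc3)c(O)cc2OC)c1O | intermediate
5 | N-methylmorpholinium hydroxyboronate ate complex of 4: 3,5-bis(trifluoromethyl)phenyl(hydroxy)borate bridging the inner 2,2'-oxygens (not isolated) | C[NH+]1CCOCC1.O[B-]1(c2cc(C(F)(F)F)cc(C(F)(F)F)c2)Oc2c(C(=O)/C=C/c3ccc(O)cc3)c(O)cc(OC)c2-c2c(OC)cc(O)c(C(=O)/C=C/c3ccc(O)cc3)c2O1 | intermediate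
6 | mono-cyclised hemiboronate: 8-aryl-5-hydroxy-7-methoxyflavanone whose 8-aryl group is the remaining chalcone ring with its inner oxygen carrying ArB(OH) (dative C=O→B bond not drawn; C2 epimers; not isolated) | Oc1cc(OC)c(-c2c(OC)cc(O)c(C(=O)/C=C/c3ccc(O)cc3)c2OB(O)c2cc(C(F)(F)F)cc(C(F)(F)F)c2)c2OC(c3ccc(O)cc3)CC(=O)c12 | intermediate
7 | 6,8''-biflavanone held as the O5-aryl(hydroxy)boron chelate of its 6-linked unit (dative C4=O→B bond not drawn; diastereomer mixture; not isolated) | Oc1cc(OC)c(-c2c(OC)cc3OC(c4ccc(O)cc4)CC(=O)c3c2OB(O)c2cc(C(F)(F)F)cc(C(F)(F)F)c2)c2OC(c3ccc(O)cc3)CC(=O)c12 | intermediate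
8 | 5,5''-dihydroxy-2,2''-bis(4-hydroxyphenyl)-7,7''-dimethoxy-6,8''-biflavanone (diastereomer mixture at C2, C2'' and the axis; not isolated) | COc1cc2OC(c3ccc(O)cc3)CC(=O)c2c(O)c1-c1c(OC)cc(O)c2C(=O)CC(c3ccc(O)cc3)Oc12 | intermediate
9 | DMGF, 7,7''-di-O-methylagathisflavone (6,8''-linked dimer of 5,4'-dihydroxy-7-methoxyflavone; axis unassigned) | COc1cc2oc(-c3ccc(O)cc3)cc(=O)c2c(O)c1-c1c(OC)cc(O)c2c(=O)cc(-c3ccc(O)cc3)oc12 | target

**Step count and risks**

Total step count: 3. Longest linear sequence: 3 (1 → 2 → 4 → 9).

Steps most likely to fail:

Step 3 (proposed new step). The regiocontrol is untested and can leak in two ways. A second boron-bound oxygen may be delivered, which gives the 8,8'' isomer. Background closure through outer hydroxyls, or base-induced reopening and reclosing of a flavanone ring, gives the 6,6'' isomer. Ring iodination of the electron-rich rings under iodine/DMSO is a minor further risk. Fallback with known chemistry, setting out from 4 and coming back at 9: drop the template and heat 4 directly with I2 (20 mol %) in DMSO at 130 °C, the standard oxidative cyclisation of 2'-hydroxychalcones to flavones. Both arms then close without control; if the two closures were independent and unbiased the mixed 6,8'' product would be the largest component (two of the four closure combinations, at most about half of the material), but any intrinsic preference for closure through the outer hydroxyls would shift the mixture toward the 6,6'' isomer. Target 9 is separated by chromatography or preparative HPLC from the symmetric 6,6''-linked isomer F5 and the symmetric 8,8''-linked isomer F6.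

Step 1. The product 2 is still an electron-rich phenol with one free position per ring, so over-oxidation and oligomerisation compete, and it chelates iron strongly. Fallback, setting out from 1 and coming back at 2, with an aryl-halide coupling in place of the oxidative one: exhaustive O-methylation of 1 (Me2SO4, K2CO3, acetone, reflux) gives 2',4',6'-trimethoxyacetophenone F1. Iodination (N-iodosuccinimide, cat. CF3CO2H, MeCN) gives 3'-iodo-2',4',6'-trimethoxyacetophenone F2. Ullmann homocoupling (copper powder, DMF, 150 °C) gives 3,3'-diacetyl-2,2',4,4',6,6'-hexamethoxybiphenyl F3. Chelation-controlled cleavage of the four methoxy groups ortho to the acetyl groups (excess BCl3, CH2Cl2, 0 °C → rt; AlCl3 in chlorobenzene if the second ortho ether is slow) returns 2 with the 6,6'-methoxy groups intact.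

Step 2. The polyanionic diketone and the phenoxide form of the aldehyde are both poor aldol partners, so conversion may be low, and the 2',6'-dihydroxychalcone arms of 4 cyclise easily if work-up is warm or near neutral. Fallback, setting out from 2 and coming back at 4, with a protecting-group strategy: condense 2 with commercial 4-(methoxymethoxy)benzaldehyde (KOH, EtOH, rt), where the aldehyde is no longer deactivated, to give the bis(methoxymethyl) ether of the bichalcone F4. Then remove the two methoxymethyl groups with HCl in MeOH/THF at 0 °C → rt, stopping before flavanone formation, to give 4.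

**Further compounds**

F1 | step 1 | 2',4',6'-trimethoxyacetophenone | CC(=O)c1c(OC)cc(OC)cc1OC
F2 | step 1 | 3'-iodo-2',4',6'-trimethoxyacetophenone | CC(=O)c1c(OC)cc(OC)c(I)c1OC
F3 | step 1 | 3,3'-diacetyl-2,2',4,4',6,6'-hexamethoxybiphenyl | CC(=O)c1c(OC)cc(OC)c(-c2c(OC)c(C(C)=O)c(OC)cc2OC)c1OC
F4 | step 2 | bichalcone 4 with both 4-hydroxyphenyl groups as methoxymethyl ethers | COCOc1ccc(/C=C/C(=O)c2c(O)cc(OC)c(-c3c(O)c(C(=O)/C=C/c4ccc(OCOC)cc4)c(O)cc3OC)c2O)cc1
F5 | step 3 | 6,6''-linked isomer of 9 (5,5''-dihydroxy-2,2''-bis(4-hydroxyphenyl)-7,7''-dimethoxy-6,6''-biflavone) | COc1cc2oc(-c3ccc(O)cc3)cc(=O)c2c(O)c1-c1c(OC)cc2oc(-c3ccc(O)cc3)cc(=O)c2c1O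
F6 | step 3 | 8,8''-linked isomer of 9 (7,7''-di-O-methylcupressuflavone) | COc1cc(O)c2c(=O)cc(-c3ccc(O)cc3)oc2c1-c1c(OC)cc(O)c2c(=O)cc(-c3ccc(O)cc3)oc12
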